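Compound numbers are those of the steps below: **12** is the ring-expansion precursor, **15** its product, **20** the target.

## Analysis of the target

Compound 20 is 7-hydroxy-6-methoxy-3-(3,4,5-trimethoxyphenyl)-4H-chromen-4-one, an isoflavone: benzo ring A is fused to pyranone ring C, and aryl ring B sits on C3. It has no stereocentre, so the whole problem is regiochemical: five oxygen substituents on two benzene rings, four of them methyl ethers and one a free phenol. The sensitive sites are the acidic C7 hydroxyl (para to the C4 carbonyl), the C2=C3 enol ether of ring C (opened by hydroxide), and the three adjacent methoxyls of ring B, whose central one is the first to be lost to strong Lewis acids. The hard part is the 6-methoxy-7-hydroxy pair: telling two neighbouring oxygens apart late, by selective methylation or demethylation, is unreliable, so they should differ from the moment they are introduced. The strategy rests on ring A (C4a, C5, C6, C7, C8, C8a): the oxygen on C8a (O1) and the methoxyl on C6 are para, as in a hydroquinone monomethyl ether, C7 carries one more oxygen, and C5 and C8 are CH. This is the pattern that a 4-alkenyl-4-methoxy-3-alkoxycyclobut-2-enone with hydrogen on C2 gives on thermal ring expansion. The ring carbonyl becomes the C8a hydroxyl, C2–H becomes C8, the C3 alkoxyl becomes the C7 oxygen, the C4 methoxyl becomes the C6 methoxyl, and the two alkene carbons become C5 and C4a. Ring C then needs only one carbon (C2) between the new phenol and the benzylic position.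

## Retrosynthetic reasoning

**20 to 19.** The last bond made is the O–H on C7, by removing a secondary alkyl ether from 19. The C7 oxygen needs a mask that a reagent can tell apart from four methyl ethers. An isopropyl group does this because it leaves with carbocation character, and it costs no step because it is already present in 1.

**19 to 17.** Ring C is cut at O1–C2 and C2–C3, which removes the single carbon C2 and leaves the 2-hydroxyphenyl benzyl ketone 17. Both bonds form in one operation with a formamide acetal through enaminone 18. Cutting here, and not at the C3–aryl bond, keeps ring B attached from the start and avoids a halogenated chromone and a cross-coupling.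

**17 to 16 to 15.** The C4 carbonyl is taken back to a silyl-protected alcohol, because the chain has to pass through an alkenyllithium (10) that a ketone would not survive. Forward, this is a desilylation and a benzylic oxidation.

**15 to 12 (key disconnection).** Ring A is unravelled: the C4a–C8a bond is cut and the C8a–C8 unit is folded back onto C6, which gives cyclobutenone 12. A benzene ring with four different substituents is thereby reduced to a four-membered ring whose substituents are each placed by carbonyl chemistry. The forward reaction has to open the cyclobutenone with the alkenyl group turned towards the ketene and close the six-membered ring at the alkene terminus.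

**12 to 9 and 3.** The bond between the quaternary carbon of 12 and the alkene (the future C6–C5 bond) and the O–CH3 bond are cut. Forward, alkenyllithium 10 must add to the carbonyl of 3 that lies next to the alkoxy-bearing carbon, and the resulting alkoxide 11 must be methylated on oxygen.

**3 to 2 to 1.** The ring hydrogen of 3 (the future C8–H) replaces one isopropoxy group of 1. A single hydride addition gives 2, and acid then transposes the oxygen pattern with loss of one isopropoxy group. Starting from 1 gives a four-carbon ring that already carries the C7 oxygen in protected form.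

**9 to 7 to 6 to 4 and 5.** The (E)-iodoalkene 9 comes from terminal alkyne 7 by syn hydrometalation (8) and halogenation. The bond between the alkyne and the carbinol carbon is cut to give aldehyde 4 and acetylide 5. This places ring B and the future C3 and C4 carbons in one fragment from purchasable materials.

## Alternatives that were turned down

**Alternative 1:** Disconnection at C3–C4 and O1–C2. Ring A arrives as an aroyl chloride, and C2, C3 and ring B arrive as an enamine.
- Forward key step: 4-[(E)-2-(3,4,5-trimethoxyphenyl)ethenyl]morpholine A1 (from 4 and morpholine) is acylated at its aryl-bearing carbon by 2-(acetyloxy)-4-(benzyloxy)-5-methoxybenzoyl chloride A2. Acidic work-up frees the ortho phenol, which adds to the iminium carbon and displaces morpholine. The product is 7-(benzyloxy)-6-methoxy-3-(3,4,5-trimethoxyphenyl)-4H-chromen-4-one A3, and hydrogenolysis would finish the synthesis.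
- For: the route is convergent, one operation builds ring C, and the final debenzylation cannot touch a methyl ether. On that last point it is stronger than the Lewis acid dealkylation of step 11.
- Against: the whole regiochemical problem moves into A2, a benzoic acid with three different oxygen substituents that has to be made by successive selective alkylations of a polyhydroxybenzoic acid. A1 is conjugated with ring B and only moderately nucleophilic, and A2 is hindered by its ortho ester, so N-acylation, acetyl transfer and enamine hydrolysis compete with C-acylation.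
- Comparison: it is probably shorter than the eleven steps proposed here. The chosen route offers instead three ring A oxygens that are differentiated by their origin and not by selective alkylation, and a key step whose regiochemistry is fixed by connectivity.

**Alternative 2:** Disconnection of ring A at C5–C6 and C4a–C8a into an ynone and an oxygenated diene.
- Forward key step: [(1,4-dimethoxybuta-1,3-diene-1,3-diyl)bis(oxy)]bis(trimethylsilane) A4 adds across the triple bond of 1-(3,4,5-trimethoxyphenyl)but-3-yn-2-one A5 (the oxidation product of 6). Acidic work-up expels methanol and the silyl groups and gives 1-(2,4-dihydroxy-5-methoxyphenyl)-2-(3,4,5-trimethoxyphenyl)ethan-1-one A6, which would be closed to 20 with a one-carbon reagent.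
- For: this is the shortest plan and needs no protecting group on ring A, so it is clearly stronger on step economy.
- Against: A4 is a tetraoxygenated diene that is sensitive to moisture and is formed as a mixture of geometric isomers. A5 is a terminal, benzylic, enolisable ynone that isomerises and polymerises readily. The regiochemistry depends on the polarisation of two reactive partners in an intermolecular step. The free, acidic C7 hydroxyl of A6 can be methylated by a formamide acetal during ring C closure, which would erase the 6/7 differentiation.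
- Comparison: the chosen route is longer. It offers in return stable, isolable intermediates, an intramolecular ring closure, and a C7 oxygen that stays masked until the last step.

**Alternative 3:** Disconnection of ring C at C4–C4a, an intramolecular acylation of ring A.
- Forward key step: 3-[4-methoxy-3-(propan-2-yloxy)phenoxy]-2-(3,4,5-trimethoxyphenyl)prop-2-enoic acid A7 is activated by P2O5 in methanesulfonic acid. Its acyl carbon attacks the ring A carbon para to the isopropoxy group and gives 6-methoxy-7-(propan-2-yloxy)-3-(3,4,5-trimethoxyphenyl)-4H-chromen-4-one A8, which is identical with 19 and would be deprotected as in step 11.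
- For: A8 is reached in about four steps from a preformed ring A phenol and an arylacetate, so it is much stronger on step count.
- Against: the strongly acidic medium can remove the isopropyl group before or during cyclisation, and the freed phenol is then sulfonylated or acylated. The aryloxyacrylic acid can lose its phenol by acid-catalysed cleavage of the enol ether. Only the geometric isomer with the carboxyl cis to the aryloxy group can close. The very electron-rich ring B is open to intermolecular acylation. The ring A phenol, with its two different alkoxy groups, still has to be made separately.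
- Comparison: it is shorter than the chosen route and shares its last step. The chosen route offers instead a ring A assembled under neutral thermal conditions, with no electrophilic substitution whose position has to be controlled.

Key step: step 7

Assumption: aldehyde 4 is purchased and used freshly distilled, because arylacetaldehydes oligomerise on storage. All stereocentres along the route are carried racemic or as diastereomer mixtures, since each is destroyed before the achiral target is reached.

## Route

**Step 1**  
Reactants: 1 3,4-di(propan-2-yloxy)cyclobut-3-ene-1,2-dione (diisopropyl squarate)  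
Product: 2 4-hydroxy-2,3-di(propan-2-yloxy)cyclobut-2-en-1-one (racemic)  
Conditions: LiAlH(OtBu)3 (1.1 equiv), THF, −78 → −20 °C; then H2O, filter  
Reagents that add atoms: none  
Why: The bulky alkoxyaluminium hydride adds once, in 1,2-fashion, to one of the two equivalent carbonyl groups (chemoselective monoreduction); the alkoxide is not reduced further at low temperature, and the new stereocentre is racemic and is lost in step 2.

**Step 2**  
Reactants: 2 4-hydroxy-2,3-di(propan-2-yloxy)cyclobut-2-en-1-one  
Product: 3 3-(propan-2-yloxy)cyclobut-3-ene-1,2-dione  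
Conditions: conc. aq. HCl (cat.), CH2Cl2, rt  
Reagents that add atoms: water, `O`  
Why: Acid ionises the allylic hydroxyl to a dialkoxy-stabilised cyclobutenyl cation, water is taken up at the alkoxy-bearing terminus and propan-2-ol is expelled (allylic transposition with hydrolysis of the vinylogous ester), which leaves hydrogen on the former carbinol carbon and restores the 1,2-dione.

**Step 3**  
Reactants: 4 (3,4,5-trimethoxyphenyl)acetaldehyde; 5 ethynylmagnesium bromide  
Product: 6 1-(3,4,5-trimethoxyphenyl)but-3-yn-2-ol (racemic)  
Conditions: 5 (0.5 M in THF, 1.3 equiv), THF, −78 → 0 °C; aq. NH4Cl  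
Reagents that add atoms: ethynylmagnesium bromide 5, `C#C[Mg]Br`  
Why: Grignard 1,2-addition of an acetylide to an aldehyde; the weakly basic sp-hybridised nucleophile at low temperature keeps enolisation of the arylacetaldehyde in check, and the carbinol centre is formed racemic, which does not matter because it is oxidised in step 9.

**Step 4**  
Reactants: 6 1-(3,4,5-trimethoxyphenyl)but-3-yn-2-ol  
Product: 7 tert-butyl(dimethyl){[1-(3,4,5-trimethoxyphenyl)but-3-yn-2-yl]oxy}silane (racemic)  
Conditions: TBSCl (1.2 equiv), imidazole (2.5 equiv), DMF, rt  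
Reagents that add atoms: tert-butyl(chloro)dimethylsilane, `CC(C)(C)[Si](C)(C)Cl`  
Why: Standard imidazole-promoted silylation of a secondary alcohol; the silyl ether masks the acidic OH for the organolithium step and is orthogonal to the aryl methyl ethers.

**Step 5**  
Reactants: 7 tert-butyl(dimethyl){[1-(3,4,5-trimethoxyphenyl)but-3-yn-2-yl]oxy}silane  
Product: 9 tert-butyl{[(3E)-4-iodo-1-(3,4,5-trimethoxyphenyl)but-3-en-2-yl]oxy}dimethylsilane (racemic), via alkenylzirconocene chloride 8 (not isolated)  
Conditions: Cp2Zr(H)Cl (1.3 equiv), THF, rt, dark; then I2 (1.3 equiv), 0 °C  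
Reagents that add atoms: iodine, `II`  
Why: Hydrozirconation of the terminal alkyne is a syn addition that places zirconium on the terminal carbon, and iodinolysis of the C–Zr bond goes with retention, so only the (E)-1-iodoalkene is expected; the propargylic silyl ether is tolerated.

**Step 6**  
Reactants: 9 tert-butyl{[(3E)-4-iodo-1-(3,4,5-trimethoxyphenyl)but-3-en-2-yl]oxy}dimethylsilane; 3 3-(propan-2-yloxy)cyclobut-3-ene-1,2-dione  
Product: 12 4-[(1E)-3-{[tert-butyl(dimethyl)silyl]oxy}-4-(3,4,5-trimethoxyphenyl)but-1-en-1-yl]-4-methoxy-3-(propan-2-yloxy)cyclobut-2-en-1-one (racemic diastereomer mixture), via alkenyllithium 10 (not isolated), via lithium alkoxide 11 (not isolated)  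
Conditions: t-BuLi (2.05 equiv), Et2O, −78 °C; cannulate into 3 (1.1 equiv) in THF, −78 °C; then MeOTf (2 equiv), −78 → 0 °C; Et3N quench, chromatography on Et3N-deactivated silica  
Reagents that add atoms: methyl trifluoromethanesulfonate, `COS(=O)(=O)C(F)(F)F`  
Why: Lithium–iodine exchange with two equivalents of t-BuLi keeps the alkene geometry; the alkenyllithium then undergoes 1,2-addition to the more electrophilic ketone of 3 (the carbonyl next to the alkoxy-bearing carbon, not the vinylogous ester carbonyl), inverse addition at −78 °C limits double addition, and the hard lithium alkoxide is O-methylated in the same flask; the two stereocentres give a diastereomer mixture that converges in step 7.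

**Step 7**  
Reactants: 12 4-[(1E)-3-{[tert-butyl(dimethyl)silyl]oxy}-4-(3,4,5-trimethoxyphenyl)but-1-en-1-yl]-4-methoxy-3-(propan-2-yloxy)cyclobut-2-en-1-one  
Product: 15 2-[1-{[tert-butyl(dimethyl)silyl]oxy}-2-(3,4,5-trimethoxyphenyl)ethyl]-4-methoxy-5-(propan-2-yloxy)phenol (racemic), via dienylketene 13 (not isolated), via cyclohexadienone 14 (not isolated)  
Conditions: degassed toluene (0.02 M), 110 °C, base-washed glassware, argon  
Reagents that add atoms: none  
Why: On heating, the cyclobutenone undergoes a conrotatory four-electron electrocyclic opening of the bond between the carbonyl carbon and the quaternary carbon. The methoxyl on the quaternary carbon, a lone-pair donor, rotates outward (torquoselectivity), so the alkenyl group turns inward and lies cis to the ketene in (Z)-dienylketene 13. Ring A then closes by a thermal disrotatory six-electron electrocyclisation in which the ketene carbon (future C8a) bonds to the distal alkene carbon (future C4a), giving cyclohexa-2,4-dienone 14. Enolisation of 14, driven by aromatisation, gives phenol 15. The closest known reaction type is the Moore rearrangement of 4-alkenyl-4-hydroxy- or 4-alkoxycyclobutenones derived from squaric esters to hydroquinones and their monoethers. No stereocentre is created: the sp3 ring carbon of 14 is flattened on enolisation and the silyloxy-bearing carbon is a racemic spectator, so both diastereomers of 12 give the same product. The selectivity needed is the sense of rotation in the ring opening, which the donor oxygen on the quaternary carbon secures; an opening with the alkenyl group outward is unproductive and reverts to 12. The positions of the ring A substituents follow from connectivity alone: ring carbonyl to the C8a hydroxyl, quaternary methoxyl to C6, isopropoxyl to C7 and the ring hydrogen to C8.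

**Step 8**  
Reactants: 15 2-[1-{[tert-butyl(dimethyl)silyl]oxy}-2-(3,4,5-trimethoxyphenyl)ethyl]-4-methoxy-5-(propan-2-yloxy)phenol  
Product: 16 2-[1-hydroxy-2-(3,4,5-trimethoxyphenyl)ethyl]-4-methoxy-5-(propan-2-yloxy)phenol (racemic)  
Conditions: TBAF (2.5 equiv), AcOH (2.5 equiv), THF, 0 °C → rt; neutral aqueous work-up, crude product used directly  
Reagents that add atoms: none  
Why: Fluoride-induced cleavage of the silyl ether; acetic acid buffers the medium so that the electron-rich phenoxide is not exposed to strong base and air and the acid-sensitive benzylic alcohol is not ionised.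

**Step 9**  
Reactants: 16 2-[1-hydroxy-2-(3,4,5-trimethoxyphenyl)ethyl]-4-methoxy-5-(propan-2-yloxy)phenol  
Product: 17 1-[2-hydroxy-5-methoxy-4-(propan-2-yloxy)phenyl]-2-(3,4,5-trimethoxyphenyl)ethan-1-one  
Conditions: activated MnO2 (15 equiv), CH2Cl2, rt, argon  
Reagents that add atoms: none  
Why: Heterogeneous MnO2 oxidation of a benzylic secondary alcohol under neutral conditions; the alcohol is activated by the electron-rich ring, and once the ketone forms the ortho hydroxyl is hydrogen-bonded to it, which protects the phenol from further oxidation.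

**Step 10**  
Reactants: 17 1-[2-hydroxy-5-methoxy-4-(propan-2-yloxy)phenyl]-2-(3,4,5-trimethoxyphenyl)ethan-1-one  
Product: 19 6-methoxy-7-(propan-2-yloxy)-3-(3,4,5-trimethoxyphenyl)-4H-chromen-4-one, via enaminone 18 (not isolated)  
Conditions: Me2NCH(OMe)2 (3 equiv), toluene, 100 °C  
Reagents that add atoms: N,N-dimethylformamide dimethyl acetal, `COC(OC)N(C)C`  
Why: The formamide acetal condenses with the methylene group activated by both the ketone and ring B to give enaminone 18, and the chelated ortho phenol then adds to the enamine carbon and expels dimethylamine (addition–elimination, 6-endo-trig), closing ring C; this is the standard deoxybenzoin route to isoflavones, and no other free hydroxyl is present for the acetal to methylate.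

**Step 11**  
Reactants: 19 6-methoxy-7-(propan-2-yloxy)-3-(3,4,5-trimethoxyphenyl)-4H-chromen-4-one  
Product: 20 7-hydroxy-6-methoxy-3-(3,4,5-trimethoxyphenyl)-4H-chromen-4-one  
Conditions: BCl3 (1 M in CH2Cl2, 3 equiv), CH2Cl2, −78 → 0 °C; then aq. NaHCO3  
Reagents that add atoms: none  
Why: BCl3 coordinates the ether oxygens and the secondary isopropyl group departs with carbocation character far faster than chloride can attack a methyl group, so the isopropyl aryl ether is cleaved selectively at low temperature; no methoxyl lies peri or ortho to the carbonyl to be removed through chelation, and a short reaction time protects the three adjacent methoxyls of ring B.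

## Compound list

```
1 | 3,4-di(propan-2-yloxy)cyclobut-3-ene-1,2-dione (diisopropyl squarate) | CC(C)OC1=C(OC(C)C)C(=O)C1=O | starting material
2 | 4-hydroxy-2,3-di(propan-2-yloxy)cyclobut-2-en-1-one (racemic) | CC(C)OC1=C(OC(C)C)C(O)C1=O | intermediate
3 | 3-(propan-2-yloxy)cyclobut-3-ene-1,2-dione | CC(C)OC1=CC(=O)C1=O | intermediate
4 | (3,4,5-trimethoxyphenyl)acetaldehyde | COc1cc(CC=O)cc(OC)c1OC | starting material
5 | ethynylmagnesium bromide | C#C[Mg]Br | starting material
6 | 1-(3,4,5-trimethoxyphenyl)but-3-yn-2-ol (racemic) | C#CC(O)Cc1cc(OC)c(OC)c(OC)c1 | intermediate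
7 | tert-butyl(dimethyl){[1-(3,4,5-trimethoxyphenyl)but-3-yn-2-yl]oxy}silane (racemic) | C#CC(O[Si](C)(C)C(C)(C)C)Cc1cc(OC)c(OC)c(OC)c1 | intermediate
8 | chlorobis(cyclopentadienyl)[(1E)-3-{[tert-butyl(dimethyl)silyl]oxy}-4-(3,4,5-trimethoxyphenyl)but-1-en-1-yl]zirconium (racemic) | Cl[Zr](/C=C/C(O[Si](C)(C)C(C)(C)C)Cc1cc(OC)c(OC)c(OC)c1)(C1C=CC=C1)C1C=CC=C1 | intermediate (not isolated)
9 | tert-butyl{[(3E)-4-iodo-1-(3,4,5-trimethoxyphenyl)but-3-en-2-yl]oxy}dimethylsilane (racemic) | I/C=C/C(O[Si](C)(C)C(C)(C)C)Cc1cc(OC)c(OC)c(OC)c1 | intermediate
10 | [(1E)-3-{[tert-butyl(dimethyl)silyl]oxy}-4-(3,4,5-trimethoxyphenyl)but-1-en-1-yl]lithium (racemic) | [Li]/C=C/C(O[Si](C)(C)C(C)(C)C)Cc1cc(OC)c(OC)c(OC)c1 | intermediate (not isolated)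
11 | lithium 1-[(1E)-3-{[tert-butyl(dimethyl)silyl]oxy}-4-(3,4,5-trimethoxyphenyl)but-1-en-1-yl]-4-oxo-2-(propan-2-yloxy)cyclobut-2-en-1-olate (diastereomer mixture) | O=C1C=C(OC(C)C)C1(O[Li])/C=C/C(O[Si](C)(C)C(C)(C)C)Cc1cc(OC)c(OC)c(OC)c1 | intermediate (not isolated)
12 | 4-[(1E)-3-{[tert-butyl(dimethyl)silyl]oxy}-4-(3,4,5-trimethoxyphenyl)but-1-en-1-yl]-4-methoxy-3-(propan-2-yloxy)cyclobut-2-en-1-one (racemic diastereomer mixture) | O=C1C=C(OC(C)C)C1(OC)/C=C/C(O[Si](C)(C)C(C)(C)C)Cc1cc(OC)c(OC)c(OC)c1 | intermediate
13 | (3Z,5E)-7-{[tert-butyl(dimethyl)silyl]oxy}-4-methoxy-3-(propan-2-yloxy)-8-(3,4,5-trimethoxyphenyl)octa-1,3,5-trien-1-one (racemic) | O=C=C/C(OC(C)C)=C(OC)\C=C\C(O[Si](C)(C)C(C)(C)C)Cc1cc(OC)c(OC)c(OC)c1 | intermediate (not isolated)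
14 | 6-[1-{[tert-butyl(dimethyl)silyl]oxy}-2-(3,4,5-trimethoxyphenyl)ethyl]-4-methoxy-3-(propan-2-yloxy)cyclohexa-2,4-dien-1-one (diastereomer mixture) | O=C1C=C(OC(C)C)C(OC)=CC1C(O[Si](C)(C)C(C)(C)C)Cc1cc(OC)c(OC)c(OC)c1 | intermediate (not isolated)
15 | 2-[1-{[tert-butyl(dimethyl)silyl]oxy}-2-(3,4,5-trimethoxyphenyl)ethyl]-4-methoxy-5-(propan-2-yloxy)phenol (racemic) | COc1cc(C(Cc2cc(OC)c(OC)c(OC)c2)O[Si](C)(C)C(C)(C)C)c(O)cc1OC(C)C | intermediate
16 | 2-[1-hydroxy-2-(3,4,5-trimethoxyphenyl)ethyl]-4-methoxy-5-(propan-2-yloxy)phenol (racemic) | COc1cc(C(O)Cc2cc(OC)c(OC)c(OC)c2)c(O)cc1OC(C)C | intermediate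
17 | 1-[2-hydroxy-5-methoxy-4-(propan-2-yloxy)phenyl]-2-(3,4,5-trimethoxyphenyl)ethan-1-one | COc1cc(C(=O)Cc2cc(OC)c(OC)c(OC)c2)c(O)cc1OC(C)C | intermediate
18 | 3-(dimethylamino)-1-[2-hydroxy-5-methoxy-4-(propan-2-yloxy)phenyl]-2-(3,4,5-trimethoxyphenyl)prop-2-en-1-one (alkene geometry not defined) | COc1cc(C(=O)C(=CN(C)C)c2cc(OC)c(OC)c(OC)c2)c(O)cc1OC(C)C | intermediate (not isolated)
19 | 6-methoxy-7-(propan-2-yloxy)-3-(3,4,5-trimethoxyphenyl)-4H-chromen-4-one | COc1cc2c(=O)c(-c3cc(OC)c(OC)c(OC)c3)coc2cc1OC(C)C | intermediate
20 | 7-hydroxy-6-methoxy-3-(3,4,5-trimethoxyphenyl)-4H-chromen-4-one | COc1cc2c(=O)c(-c3cc(OC)c(OC)c(OC)c3)coc2cc1O | target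
```

## Step count and least certain steps

Total: 11 steps. Longest linear sequence: 9 steps (steps 3 to 11, from aldehyde 4). The squarate branch (steps 1 and 2) joins at step 6.

**Step 7 (key step).** The ring expansion itself has close precedent. The likely failure lies in the side chain: at 110 °C the new phenol sits ortho to a benzylic silyl ether that is also para to the isopropoxy group, so thermal loss of silanol through an ortho-quinone methide, leading to a stilbene, can compete. Acylation of the product phenol by the ketene is a second possible loss at higher concentration. The fallback keeps the ring expansion but attaches the side chain afterwards. It sets out from 3 and 4 and comes back at 17.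
- Vinylmagnesium bromide is added to 3 (THF, −78 °C) to give 4-ethenyl-4-hydroxy-3-(propan-2-yloxy)cyclobut-2-en-1-one F1.
- F1 is methylated with MeI and Ag2O to 4-ethenyl-4-methoxy-3-(propan-2-yloxy)cyclobut-2-en-1-one F2.
- Heating F2 in toluene gives, by the same rearrangement on a substrate with no leaving group, 4-methoxy-3-(propan-2-yloxy)phenol F3.
- Pinnick oxidation of 4 (NaClO2, NaH2PO4, 2-methylbut-2-ene) gives (3,4,5-trimethoxyphenyl)acetic acid F4.
- Friedel–Crafts acylation of F3 with F4 in BF3·OEt2 at 70 °C, at the position ortho to the hydroxyl and para to the isopropoxy group, gives 17.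

**Step 6.** The most likely failures are attack of the alkenyllithium at the other carbonyl of 3 (the vinylogous ester carbonyl next to the CH), conjugate addition or double addition, and incomplete O-methylation of the hindered tertiary alkoxide, whose protonated form is acid-labile. The fallback uses a softer alkenylmetal and a separate neutral methylation. It sets out from 7 and 3 and comes back at 12.
- Hydrozirconation of 7 as in step 5 gives 8.
- Transmetalation with Me2Zn (toluene, −60 → 0 °C) gives methyl[(1E)-3-{[tert-butyl(dimethyl)silyl]oxy}-4-(3,4,5-trimethoxyphenyl)but-1-en-1-yl]zinc F5.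
- F5 adds to the activated ketone of 3 at 0 °C. Work-up with aq. NH4Cl gives 4-[(1E)-3-{[tert-butyl(dimethyl)silyl]oxy}-4-(3,4,5-trimethoxyphenyl)but-1-en-1-yl]-4-hydroxy-3-(propan-2-yloxy)cyclobut-2-en-1-one F6.
- F6 is methylated with MeI and Ag2O in acetonitrile to give 12.

**Step 9 (with the handling of 16 from step 8).** The benzylic alcohol of 16 is doubly activated (ortho hydroxyl, para isopropoxyl), so dehydration to a stilbene on acidic surfaces can compete. Over-oxidation of the electron-rich para-methoxyphenol by the large excess of MnO2 is the second risk. The fallback removes the free phenol before the alcohol is exposed. It sets out from 15 and comes back at 17.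
- Benzylation of 15 (BnBr, K2CO3, DMF) gives tert-butyl{1-[2-(benzyloxy)-5-methoxy-4-(propan-2-yloxy)phenyl]-2-(3,4,5-trimethoxyphenyl)ethoxy}dimethylsilane F7.
- TBAF in THF gives 1-[2-(benzyloxy)-5-methoxy-4-(propan-2-yloxy)phenyl]-2-(3,4,5-trimethoxyphenyl)ethan-1-ol F8.
- Dess–Martin oxidation gives 1-[2-(benzyloxy)-5-methoxy-4-(propan-2-yloxy)phenyl]-2-(3,4,5-trimethoxyphenyl)ethan-1-one F9.
- Hydrogenolysis (H2, Pd/C, EtOAc) gives 17.

**Step 3.** The aldehyde is easily enolised, so deprotonation by the Grignard reagent followed by aldol self-condensation can lower the conversion. The fallback replaces the aldehyde addition by an acyl substitution and a reduction. It sets out from 4 and comes back at 6.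
- Acid F4 (from 4 as described above) is converted with carbonyldiimidazole and N,O-dimethylhydroxylamine hydrochloride into N-methoxy-N-methyl-2-(3,4,5-trimethoxyphenyl)acetamide F10.
- Lithium (trimethylsilyl)acetylide (THF, −78 °C, cold acidic quench) gives 1-(3,4,5-trimethoxyphenyl)-4-(trimethylsilyl)but-3-yn-2-one F11.
- Luche reduction (NaBH4, CeCl3·7H2O, MeOH) gives 1-(3,4,5-trimethoxyphenyl)-4-(trimethylsilyl)but-3-yn-2-ol F12.
- K2CO3 in MeOH removes the silyl group and gives 6.

## Further compounds

```
F1 | step 7 | 4-ethenyl-4-hydroxy-3-(propan-2-yloxy)cyclobut-2-en-1-one (racemic) | O=C1C=C(OC(C)C)C1(O)C=C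
F2 | step 7 | 4-ethenyl-4-methoxy-3-(propan-2-yloxy)cyclobut-2-en-1-one (racemic) | O=C1C=C(OC(C)C)C1(OC)C=C
F3 | step 7 | 4-methoxy-3-(propan-2-yloxy)phenol | COc1ccc(O)cc1OC(C)C
F4 | step 7 | (3,4,5-trimethoxyphenyl)acetic acid | COc1cc(CC(=O)O)cc(OC)c1OC
F5 | step 6 | methyl[(1E)-3-{[tert-butyl(dimethyl)silyl]oxy}-4-(3,4,5-trimethoxyphenyl)but-1-en-1-yl]zinc (racemic) | C[Zn]/C=C/C(O[Si](C)(C)C(C)(C)C)Cc1cc(OC)c(OC)c(OC)c1
F6 | step 6 | 4-[(1E)-3-{[tert-butyl(dimethyl)silyl]oxy}-4-(3,4,5-trimethoxyphenyl)but-1-en-1-yl]-4-hydroxy-3-(propan-2-yloxy)cyclobut-2-en-1-one (racemic diastereomer mixture) | O=C1C=C(OC(C)C)C1(O)/C=C/C(O[Si](C)(C)C(C)(C)C)Cc1cc(OC)c(OC)c(OC)c1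
F7 | step 9 | tert-butyl{1-[2-(benzyloxy)-5-methoxy-4-(propan-2-yloxy)phenyl]-2-(3,4,5-trimethoxyphenyl)ethoxy}dimethylsilane (racemic) | COc1cc(C(Cc2cc(OC)c(OC)c(OC)c2)O[Si](C)(C)C(C)(C)C)c(OCc2ccccc2)cc1OC(C)C
F8 | step 9 | 1-[2-(benzyloxy)-5-methoxy-4-(propan-2-yloxy)phenyl]-2-(3,4,5-trimethoxyphenyl)ethan-1-ol (racemic) | COc1cc(C(O)Cc2cc(OC)c(OC)c(OC)c2)c(OCc2ccccc2)cc1OC(C)C
F9 | step 9 | 1-[2-(benzyloxy)-5-methoxy-4-(propan-2-yloxy)phenyl]-2-(3,4,5-trimethoxyphenyl)ethan-1-one | COc1cc(C(=O)Cc2cc(OC)c(OC)c(OC)c2)c(OCc2ccccc2)cc1OC(C)C
F10 | step 3 | N-methoxy-N-methyl-2-(3,4,5-trimethoxyphenyl)acetamide | CON(C)C(=O)Cc1cc(OC)c(OC)c(OC)c1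
F11 | step 3 | 1-(3,4,5-trimethoxyphenyl)-4-(trimethylsilyl)but-3-yn-2-one | C[Si](C)(C)C#CC(=O)Cc1cc(OC)c(OC)c(OC)c1
F12 | step 3 | 1-(3,4,5-trimethoxyphenyl)-4-(trimethylsilyl)but-3-yn-2-ol (racemic) | C[Si](C)(C)C#CC(O)Cc1cc(OC)c(OC)c(OC)c1
A1 | alternative 1 | 4-[(E)-2-(3,4,5-trimethoxyphenyl)ethenyl]morpholine | COc1cc(/C=C/N2CCOCC2)cc(OC)c1OC
A2 | alternative 1 | 2-(acetyloxy)-4-(benzyloxy)-5-methoxybenzoyl chloride | CC(=O)Oc1cc(OCc2ccccc2)c(OC)cc1C(=O)Cl
A3 | alternative 1 | 7-(benzyloxy)-6-methoxy-3-(3,4,5-trimethoxyphenyl)-4H-chromen-4-one | COc1cc2c(=O)c(-c3cc(OC)c(OC)c(OC)c3)coc2cc1OCc1ccccc1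
A4 | alternative 2 | [(1,4-dimethoxybuta-1,3-diene-1,3-diyl)bis(oxy)]bis(trimethylsilane) (alkene geometry not defined) | COC=C(O[Si](C)(C)C)C=C(OC)O[Si](C)(C)C
A5 | alternative 2 | 1-(3,4,5-trimethoxyphenyl)but-3-yn-2-one | C#CC(=O)Cc1cc(OC)c(OC)c(OC)c1
A6 | alternative 2 | 1-(2,4-dihydroxy-5-methoxyphenyl)-2-(3,4,5-trimethoxyphenyl)ethan-1-one | COc1cc(C(=O)Cc2cc(OC)c(OC)c(OC)c2)c(O)cc1O
A7 | alternative 3 | 3-[4-methoxy-3-(propan-2-yloxy)phenoxy]-2-(3,4,5-trimethoxyphenyl)prop-2-enoic acid (alkene geometry not defined) | COc1ccc(OC=C(C(=O)O)c2cc(OC)c(OC)c(OC)c2)cc1OC(C)C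
A8 | alternative 3 | 6-methoxy-7-(propan-2-yloxy)-3-(3,4,5-trimethoxyphenyl)-4H-chromen-4-one (identical with 19) | COc1cc2c(=O)c(-c3cc(OC)c(OC)c(OC)c3)coc2cc1OC(C)C
```
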